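## The problem

1. Numbering used throughout: C1 is the ketone carbon and C2=C3 the enone double bond (CH3 on C3). C4 and C11 are the two CH groups that carry the enone. C5 (CH) and C10 (C–CH3) are the other two four-ring carbons, C6 is the CMe2 carbon, and C7 (O-angelate), C8 (O-isovalerate) and C9 (OH) form the oxygenated chain.
2. One cyclobutane (ring A, C4–C5–C11–C10) is bridged twice. C4 and C11 are tied by C3=C2–C1 over one face (ring B, a bicyclo[3.1.1]heptenone). C5 and C10 are tied by C6–C7–C8–C9 under the other face (ring C, a bicyclo[4.1.1]octane).
3. The four ring A stereocentres can exist in the cage in only one relative arrangement, so they count as a single element. That element is decided only by whether C1 sits on C11 or on C4, because the plane through C5, C6, C7, C8, C9 and C10 would be a mirror plane of the carbon cage if the enone had no direction.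
4. The real stereochemical task is therefore to tie C7, C8 and C9 to that direction. In the closed cage the two faces of ring C differ only at a distance. Only the C9–C10 bond can carry the information into ring A, while within the chain C9 can control C8 and C7.
5. Every possible last bond of ring A ends at the quaternary C10 or at C5, which is neopentyl next to C6, and costs about the strain of a pinane. Reversible closures (Michael, aldol) therefore run backwards and SN2 closures are slow.
6. The angelate isomerises to the tiglate with acid, base, nucleophiles or heat. The C8 ester can migrate to the free C9 hydroxyl. Cationic character at C7 invites methyl shifts from C6.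
7. The enabling feature is this: C11 bears only H and the acyl carbon C1, C4 is allylic to C3=C2, and C10 carries CH3 and the chain. If C1 is removed, C11 becomes the carbonyl of a cyclobutanone flanked by C5 and C10, with an isopropenyl group on C4. That is the [2+2] adduct of the ketene C10=C11=O and the diene C5=C4–C3=C2, with the ring C chain as tether.

## Retrosynthesis

**Acyl groups, C7–O and C8–O (35 ⇒ 34 ⇒ 31 ⇒ 28 ⇒ 27).** The esters go on last because of the angelate. The 7,8-trans/8,9-cis pattern is what anti opening of an epoxide gives when the epoxide lies anti to the C9 oxygen and is attacked at C8. C7 is neopentyl, so C8 is the open position. Isovalerate then enters as the nucleophile, which sets C8 and differentiates the three oxygens without protecting-group exchanges. Dienone 27 keeps only one oxygenated stereocentre. The forward steps need face selection by the C9 silyl ether and a regioselective SN2 reaction.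

**C1–C2 and C1–C11 (27 ⇒ 25 ⇒ 24 ⇒ 20).** Cutting C2=C3 (aldol or phosphonate condensation) would leave two acyl groups on C4 and C11. These positions are related by the pseudo-mirror plane, so the closure could run in either direction. Cutting C1–C2 leaves an isopropenyl group on C4 and a formyl group on C11, which cannot be confused, and a carbonyl-ene reaction joins them. Removing C1 then gives the bicyclic ketone 20, in which ring B is gone altogether. The forward steps need both groups on the face away from ring C. The isopropenyl group is placed there by the key step, and C11 can be epimerised.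

**C5–C11 and C4–C10 (20 ⇒ 19 ⇒ 17).** Both bonds are cut at once, which opens rings A and C and leads to an acyclic acid with one relevant stereocentre. The neighbouring pairing (C4–C5 and C10–C11) has no ketene retron. Placing the carbonyl on C5 instead would put oxygen where the C6 quaternary carbon must be attached. The stereocentre C9 sits in the tether directly next to the ketene carbon C10, so the remote relation between chain and cage becomes a 1,2-induction. The forward reaction must proceed in the bridged mode, at the proximal double bond of the diene, and on one face.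

**C9–C10 (17 ⇒ 14 ⇒ 10 + 11).** An auxiliary-controlled propionate aldol sets C9 by reagent control and brings in C10, its methyl group and C11 at the acid oxidation level. The configuration at C10 is erased in the ketene, so only C9 matters. Cutting C8–C9 instead would need a Z-vinyl metal and a separate source of chirality.

**C7=C8 (10 ⇒ 5 + 6).** A Z-selective phosphonate olefination supplies C8 and C9. The Z double bond later folds the tether and carries the C7/C8 oxygens in latent form.

**C5–C6 (5 ⇒ 4 ⇒ 1 + 2).** A propargyl Claisen rearrangement joins the α-carbon of isobutyraldehyde (C6, both methyl groups and C7) to the alkyne terminus (C5). This makes the quaternary carbon next to an sp2 carbon, where enolate alkylation is not possible. Isomerisation of the allene gives the diene. Both starting materials are bulk chemicals.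

## Roads not taken

**Alternative 1:** Cut C5–C11 alone. This is the most obvious route. The cyclobutane is closed last by intramolecular alkylation of the C11 enolate in the 6–7 fused keto mesylate A1.
- The displacement is a four-membered closure at a secondary neopentyl carbon, with elimination towards C4 as the easy escape.
- A1 already holds two rings, the angular quaternary C10 and the C4/C5/C9 stereocentres, so it is hardly simpler than its product.
- The chosen plan forms two ring A bonds from an open chain and lets C9 do the stereochemical work.

**Alternative 2:** Cut C4–C10 and C5–C11 photochemically. This means a crossed enone–alkene [2+2] cycloaddition of the cross-conjugated trienone A2 to the divinyl bicyclo[3.1.1]heptenone A3, followed by ring-closing metathesis at C7=C8.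
- With a three-atom tether, the first bond of the triplet normally closes a five-membered ring, which leads to the fused adduct and not the bridged one.
- C2=C3 must be Z and competes through electrocyclisation.
- The biradical can rotate, so the orientation of the arms on C5 and C10 is not secured.
- C9 lies outside every forming ring and controls the face only weakly.
- The thermal ketene reaction keeps the alkene geometry, and the tether enforces the arm orientation.

**Alternative 3:** Cut the same two bonds, but with C5 as the ketene carbon. A vinylketene with the three-atom tether C3–C2–C1 would give the bicyclo[3.1.1]heptan-6-one A4, which is the best-precedented closure.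
- This puts the carbonyl where the target has H and the CMe2 carbon.
- C6 would have to be added as a tertiary nucleophile from the more hindered face, the tertiary alcohol removed, and C1 oxidised afterwards.
- Ring C would still have to be closed with its stereocentres far from any control element.
- The chosen plan needs only one carbon (C1) after the cycloaddition.

Key step: step 9

Assumption: the 2-methylbut-2-enoate written in the SMILES is read as the Z isomer (angelate); atom numbers C1–C11 are those defined in the first section.

## Steps

Step 1
Reactants: 1 isobutyraldehyde (2-methylpropanal); 2 2-methylbut-3-yn-2-ol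
Product: 4 2,2,5-trimethylhexa-3,4-dienal, via propargyl vinyl ether 3 (not isolated)
Conditions: TsOH (cat.), 1 in excess, toluene, reflux with water separator
Reagents that add atoms: none
Why: Acid-catalysed condensation gives the propargyl vinyl ether 3, which undergoes the propargyl Claisen rearrangement ([3,3]) to the allenyl aldehyde. The C5–C6 bond and the quaternary C6 are formed with no stereochemical issue.

Step 2
Reactants: 4 2,2,5-trimethylhexa-3,4-dienal
Product: 5 (3E)-2,2,5-trimethylhexa-3,5-dienal
Conditions: Pd(PPh3)4 (cat.), PhCO2H (cat.), toluene, 80 °C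
Reagents that add atoms: none
Why: This is a palladium hydride catalysed allene to 1,3-diene isomerisation, in which hydropalladation at the central carbon gives a π-allyl complex that loses a methyl β-hydrogen. Conjugation drives the reaction, the bulky CMe2 group should set the E geometry at C4=C5, and the aldehyde has no α-hydrogen.

Step 3
Reactants: 5 (3E)-2,2,5-trimethylhexa-3,5-dienal; 6 methyl bis(2,2,2-trifluoroethyl)phosphonoacetate
Product: 8 methyl (2Z,5E)-4,4,7-trimethylocta-2,5,7-trienoate, via phosphonate anion 7 (not isolated)
Conditions: KN(SiMe3)2, 18-crown-6, THF, −78 °C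
Reagents that add atoms: none
Why: In the Still–Gennari olefination the electron-poor phosphonate makes the elimination fast and the addition kinetically controlled, which should give the Z enoate (C7=C8). The aldehyde cannot enolise.

Step 4
Reactants: 8 methyl (2Z,5E)-4,4,7-trimethylocta-2,5,7-trienoate
Product: 9 (2Z,5E)-4,4,7-trimethylocta-2,5,7-trien-1-ol
Conditions: iBu2AlH, CH2Cl2, −78 °C; aqueous work-up
Reagents that add atoms: none
Why: This is a 1,2-reduction of an enoate to the allylic alcohol, and neither the double-bond geometries nor the diene are touched.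

Step 5
Reactants: 9 (2Z,5E)-4,4,7-trimethylocta-2,5,7-trien-1-ol
Product: 10 (2Z,5E)-4,4,7-trimethylocta-2,5,7-trienal
Conditions: Dess–Martin periodinane, CH2Cl2, 0 °C
Reagents that add atoms: none
Why: The Dess–Martin oxidation is mild and nearly neutral, so it should keep the Z geometry. The enal is used at once.

Step 6
Reactants: 10 (2Z,5E)-4,4,7-trimethylocta-2,5,7-trienal; 11 (4S)-4-benzyl-3-propanoyl-1,3-oxazolidin-2-one
Product: 14 (4S)-4-benzyl-3-[(2S,3R,4Z,7E)-3-hydroxy-2,6,6,9-tetramethyldeca-4,7,9-trienoyl]-1,3-oxazolidin-2-one, via boron enolate 12 (not isolated), via boron aldolate 13 (not isolated)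
Conditions: 11, Bu2BOTf, Et3N, CH2Cl2, −78 to 0 °C; 10, −78 °C; then H2O2, MeOH, pH 7 buffer, 0 °C
Reagents that add atoms: none
Why: In the Evans syn aldol reaction the Z boron enolate reacts through a Zimmerman–Traxler chair on the face left open by the benzyl group. This sets C9 by reagent control, while the C10 centre formed with it is erased in step 9.

Step 7
Reactants: 14 aldol adduct
Product: 15 (4S)-4-benzyl-3-[(2S,3R,4Z,7E)-3-[(tert-butyldimethylsilyl)oxy]-2,6,6,9-tetramethyldeca-4,7,9-trienoyl]-1,3-oxazolidin-2-one
Conditions: TBSOTf, 2,6-lutidine, CH2Cl2, 0 °C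
Reagents that add atoms: tert-butyldimethylsilyl triflate, CC(C)(C)[Si](C)(C)OS(=O)(=O)C(F)(F)F
Why: Silylation of the secondary alcohol blocks β-lactone formation in step 9 and provides the bulky group that steers steps 9 and 14.

Step 8
Reactants: 15 silylated imide
Product: 17 (2S,3R,4Z,7E)-3-[(tert-butyldimethylsilyl)oxy]-2,6,6,9-tetramethyldeca-4,7,9-trienoic acid, via peroxy acid 16 (not isolated)
Conditions: LiOH, H2O2, THF/H2O, 0 °C; Na2SO3; HCl to pH 3
Reagents that add atoms: hydrogen peroxide, OO
Why: Hydroperoxide attacks the exocyclic carbonyl of the imide selectively, and sulfite reduces the percarboxylate before it can act as an oxidant. The auxiliary is recovered.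

Step 9
Reactants: 17 (2S,3R,4Z,7E)-3-[(tert-butyldimethylsilyl)oxy]-2,6,6,9-tetramethyldeca-4,7,9-trienoic acid
Product: 20 (1S,2R,6R,8R)-2-[(tert-butyldimethylsilyl)oxy]-1,5,5-trimethyl-8-(prop-1-en-2-yl)bicyclo[4.1.1]oct-3-en-7-one (C11 ketone; isopropenyl on C4 anti to the C6–C9 bridge), via acid chloride 18 (not isolated), via ketene 19 (not isolated)
Conditions: 1-chloro-N,N,2-trimethylprop-1-en-1-amine, CH2Cl2, 0 °C; solution added slowly to iPr2NEt, toluene, 110 °C, high dilution
Reagents that add atoms: none
Why: Proposed new method: The chloroenamine converts 17 into acid chloride 18 without acid, and slow addition to hot iPr2NEt gives the methyl(alkyl)ketene 19, whose carbonyl carbon C11 is attacked by the diene terminus C5 while the charge building up at C4 is allylic (C4–C3–C2) and collapses onto the enolate carbon C10, an asynchronous [2+2] cycloaddition. The closest known reaction types are the intramolecular ketene–alkene [2+2] cycloaddition in its bridged mode, which gives bicyclo[3.1.1]heptan-6-ones from ketenes with a three-atom tether, and the [2+2] addition of ketenes to 1,3-dienes, which gives 3-vinylcyclobutanones with this same regiochemistry; the four-atom tether and a diene in the bridged mode are new. The C11–C5 bond closes the seven-membered ring C11–C10–C9–C8–C7–C6–C5 (exo with respect to C5=C4), the C10–C4 bond then closes the four-membered ring A, and together they make the bicyclo[4.1.1]octenone. Regioselectivity is needed against the fused mode (C10–C5 and C11–C4) and is secured by the vinyl group, since only a charge on C4 is allylic whereas the fused mode would put it on the neopentyl C5; the distal C3=C2 bond could be reached only through a ten-membered ring. C5 and C10 are set cis because the tether can span ring A on one face only, and C4 follows from the E geometry of C4=C5, which is kept in the cycloaddition and places the isopropenyl group trans to C6, on the face away from the tether. The sense of the cage relative to C9 is set by 1,2-induction: C4 should bond to the face of C10 that is anti to the bulky C9 silyl ether, so that this oxygen ends up on the side of the carbonyl bridge C11 as in 35. The Z double bond C7=C8 and the geminal methyl groups on C6 fold the tether (Thorpe–Ingold effect), and a disubstituted ketene at high dilution dimerises slowly enough to wait for a slow ring closure.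

Step 10
Reactants: 20 bicyclic ketone; 21 (methoxymethyl)triphenylphosphonium chloride
Product: 23 enol ether of 20 (C11=CH–OCH3 with C1 as the new carbon; E/Z mixture of no consequence), via ylide 22 (not isolated)
Conditions: 21, KN(SiMe3)2, THF, 0 °C; 20, 0 to 40 °C
Reagents that add atoms: none
Why: This is a Wittig methoxymethylenation in which the strained cyclobutanone carbonyl is reactive. It cannot enolise, because C10 is quaternary and an enolate towards C5 would be a bridgehead double bond (Bredt's rule).

Step 11
Reactants: 23 enol ether
Product: 24 bicyclic aldehyde (formyl C1 on C11 and isopropenyl on C4 both on the face of ring A anti to the C6–C9 bridge; other centres as in 20)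
Conditions: TsOH·H2O (cat.), acetone/H2O, rt; then DBU (cat.), CH2Cl2, rt
Reagents that add atoms: water, O
Why: Enol ether hydrolysis is followed by base equilibration at C11. The position on the bridge side is flanked by a C6 methyl group and the C9 silyl ether, so the formyl group should settle on the opposite face, and any other epimer can be equilibrated again.

Step 12
Reactants: 24 bicyclic aldehyde
Product: 25 tricyclic homoallylic alcohol (ring B closed; C1–OH of no stereochemical consequence; exocyclic methylene on C3; C9 silyl ether and C7=C8 unchanged)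
Conditions: Me2AlCl, CH2Cl2, −78 to −20 °C
Reagents that add atoms: none
Why: This is a type 2 intramolecular carbonyl-ene reaction in which the terminal carbon C2 of the isopropenyl group attacks the complexed aldehyde C1 and a methyl hydrogen is transferred. The two groups are held close in a 1,3-cis relation on ring A, and C4–H cannot be the donor because that would give a bridgehead alkene.

Step 13
Reactants: 25 tricyclic homoallylic alcohol
Product: 27 9-[(tert-butyldimethylsilyl)oxy]longipina-2,7-dien-1-one (cage centres C4, C5, C10, C11 and C9 placed as in 35), via unconjugated enone 26 (not isolated)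
Conditions: Dess–Martin periodinane, CH2Cl2, rt; then DBU (cat.), rt
Reagents that add atoms: none
Why: Oxidation gives the β,γ-unsaturated ketone, and base moves the exocyclic double bond into conjugation (C2=C3), which is the only conjugated position the cage allows.

Step 14
Reactants: 27 dienone
Product: 28 7,8-epoxide of 27 (epoxide oxygen on the face of ring C opposite to the C9 silyl ether, the C4 side)
Conditions: mCPBA, CH2Cl2, 0 °C
Reagents that add atoms: 3-chloroperoxybenzoic acid, O=C(OO)c1cccc(Cl)c1
Why: In this Prilezhaev epoxidation the electron-poor enone double bond stays untouched. The cage offers two almost equal faces at C7=C8, so the neighbouring bulky silyl ether should decide and direct the peracid anti to itself, which sets C7.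

Step 15
Reactants: 28 epoxide; 29 isovaleric acid (3-methylbutanoic acid)
Product: 31 9-[(tert-butyldimethylsilyl)oxy]-7-hydroxy-8-(3-methylbutanoyloxy)longipin-2-en-1-one (C7, C8 and C9 placed as in 35), via cesium isovalerate 30 (not isolated)
Conditions: 29 (excess), Cs2CO3 (substoichiometric), DMF, 90 °C
Reagents that add atoms: none
Why: This is an SN2 opening of the epoxide by a carboxylate in which C7 is neopentyl, so attack should go to C8 with inversion. That places the C8 oxygen cis to the C9 oxygen and leaves the C7 hydroxyl trans and free, while excess acid protonates the alkoxide and suppresses acyl migration.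

Step 16
Reactants: 31 hydroxy ester; 32 angelic acid ((2Z)-2-methylbut-2-enoic acid)
Product: 34 7-angeloyloxy-9-[(tert-butyldimethylsilyl)oxy]-8-(3-methylbutanoyloxy)longipin-2-en-1-one, via mixed anhydride 33 (not isolated)
Conditions: 32, 2,4,6-trichlorobenzoyl chloride, Et3N, toluene, rt; then 31, 80 °C
Reagents that add atoms: none
Why: This is an acylation through a Yamaguchi-type mixed anhydride without a nucleophilic catalyst, the variant used for hindered alcohols because it avoids the addition–elimination path that turns angelate into tiglate.

Step 17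
Reactants: 34 silyl ether
Product: 35 (4R,5S,7S,8S,9S,10R,11R)-7-angeloyloxy-9-hydroxy-8-(3-methylbutanoyloxy)longipin-2-en-1-one (CNP0128158.1)
Conditions: HF·pyridine, THF, 0 °C to rt
Reagents that add atoms: none
Why: Fluoride-mediated desilylation in acidic medium avoids an alkoxide at C9, so the C8 ester should not migrate and the angelate and the enone are left alone.

## Compound list

1 | isobutyraldehyde | CC(C)C=O | starting material
2 | 2-methylbut-3-yn-2-ol | CC(C)(O)C#C | starting material
3 | 3-methyl-3-[(2-methylprop-1-en-1-yl)oxy]but-1-yne | CC(C)=COC(C)(C)C#C | intermediate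
4 | 2,2,5-trimethylhexa-3,4-dienal | O=CC(C)(C)C=C=C(C)C | intermediate
5 | (3E)-2,2,5-trimethylhexa-3,5-dienal | O=CC(C)(C)/C=C/C(C)=C | intermediate
6 | methyl bis(2,2,2-trifluoroethyl)phosphonoacetate | COC(=O)CP(=O)(OCC(F)(F)F)OCC(F)(F)F | starting material
7 | potassium salt of 6 (phosphonate anion) | COC(=O)[CH-]P(=O)(OCC(F)(F)F)OCC(F)(F)F.[K+] | intermediate
8 | methyl (2Z,5E)-4,4,7-trimethylocta-2,5,7-trienoate | COC(=O)/C=C\C(C)(C)/C=C/C(C)=C | intermediate
9 | (2Z,5E)-4,4,7-trimethylocta-2,5,7-trien-1-ol | OC/C=C\C(C)(C)/C=C/C(C)=C | intermediate
10 | (2Z,5E)-4,4,7-trimethylocta-2,5,7-trienal | O=C/C=C\C(C)(C)/C=C/C(C)=C | intermediate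
11 | (4S)-4-benzyl-3-propanoyl-1,3-oxazolidin-2-one | CCC(=O)N1[C@H](COC1=O)Cc1ccccc1 | starting material
12 | (Z)-dibutylboron enolate of 11 | C/C=C(\OB(CCCC)CCCC)N1[C@H](COC1=O)Cc1ccccc1 | intermediate
13 | dibutylboron aldolate of 14 | O=C1OC[C@H](Cc2ccccc2)N1C(=O)[C@@H](C)[C@H](OB(CCCC)CCCC)/C=C\C(C)(C)/C=C/C(C)=C | intermediate
14 | syn aldol adduct (2S,3R,4Z,7E) | O=C1OC[C@H](Cc2ccccc2)N1C(=O)[C@@H](C)[C@H](O)/C=C\C(C)(C)/C=C/C(C)=C | intermediate
15 | silyl ether of 14 | O=C1OC[C@H](Cc2ccccc2)N1C(=O)[C@@H](C)[C@H](O[Si](C)(C)C(C)(C)C)/C=C\C(C)(C)/C=C/C(C)=C | intermediate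
16 | peroxy acid of 17 | OOC(=O)[C@@H](C)[C@H](O[Si](C)(C)C(C)(C)C)/C=C\C(C)(C)/C=C/C(C)=C | intermediate
17 | (2S,3R,4Z,7E)-3-[(tert-butyldimethylsilyl)oxy]-2,6,6,9-tetramethyldeca-4,7,9-trienoic acid | OC(=O)[C@@H](C)[C@H](O[Si](C)(C)C(C)(C)C)/C=C\C(C)(C)/C=C/C(C)=C | intermediate
18 | acid chloride of 17 | ClC(=O)[C@@H](C)[C@H](O[Si](C)(C)C(C)(C)C)/C=C\C(C)(C)/C=C/C(C)=C | intermediate
19 | (3R,4Z,7E)-3-[(tert-butyldimethylsilyl)oxy]-2,6,6,9-tetramethyldeca-1,4,7,9-tetraen-1-one (ketene) | O=C=C(C)[C@H](O[Si](C)(C)C(C)(C)C)/C=C\C(C)(C)/C=C/C(C)=C | intermediate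
20 | (1S,2R,6R,8R)-2-[(tert-butyldimethylsilyl)oxy]-1,5,5-trimethyl-8-(prop-1-en-2-yl)bicyclo[4.1.1]oct-3-en-7-one | C1=C[C@@H](O[Si](C)(C)C(C)(C)C)[C@@]2(C)C(=O)[C@H]([C@@H]2C(C)=C)C1(C)C | intermediate
21 | (methoxymethyl)triphenylphosphonium chloride | COC[P+](c1ccccc1)(c1ccccc1)c1ccccc1.[Cl-] | starting material
22 | (methoxymethylidene)triphenylphosphorane | COC=P(c1ccccc1)(c1ccccc1)c1ccccc1 | intermediate
23 | methoxymethylidene derivative of 20 | C1=C[C@@H](O[Si](C)(C)C(C)(C)C)[C@@]2(C)C(=COC)[C@H]([C@@H]2C(C)=C)C1(C)C | intermediate
24 | bicyclic aldehyde (C11–CHO and C4-isopropenyl anti to the bridge) | C1=C[C@@H](O[Si](C)(C)C(C)(C)C)[C@@]2(C)[C@H](C=O)[C@H]([C@@H]2C(C)=C)C1(C)C | intermediate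
25 | tricyclic homoallylic alcohol (C1–OH, C3 exocyclic methylene) | C1=C[C@@H](O[Si](C)(C)C(C)(C)C)[C@@]2(C)[C@@H]3C(O)CC(=C)[C@H]2[C@@H]3C1(C)C | intermediate
26 | unconjugated enone (C1 ketone, C3 exocyclic methylene) | C1=C[C@@H](O[Si](C)(C)C(C)(C)C)[C@@]2(C)[C@@H]3C(=O)CC(=C)[C@H]2[C@@H]3C1(C)C | intermediate
27 | 9-[(tert-butyldimethylsilyl)oxy]longipina-2,7-dien-1-one | C1=C[C@@H](O[Si](C)(C)C(C)(C)C)[C@@]2(C)[C@@H]3C(=O)C=C(C)[C@H]2[C@@H]3C1(C)C | intermediate
28 | 7,8-epoxide of 27, anti to the silyl ether | O4[C@@H]1[C@H]4[C@@H](O[Si](C)(C)C(C)(C)C)[C@@]2(C)[C@@H]3C(=O)C=C(C)[C@H]2[C@@H]3C1(C)C | intermediate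
29 | isovaleric acid | CC(C)CC(=O)O | starting material
30 | cesium isovalerate | CC(C)CC(=O)[O-].[Cs+] | intermediate
31 | 7-hydroxy 8-isovalerate 9-silyl ether | O[C@@H]1[C@@H](OC(=O)CC(C)C)[C@@H](O[Si](C)(C)C(C)(C)C)[C@@]2(C)[C@@H]3C(=O)C=C(C)[C@H]2[C@@H]3C1(C)C | intermediate
32 | angelic acid | C/C=C(/C)C(=O)O | starting material
33 | angelic 2,4,6-trichlorobenzoic anhydride | C/C=C(/C)C(=O)OC(=O)c1c(Cl)cc(Cl)cc1Cl | intermediate
34 | 7-angelate 8-isovalerate 9-silyl ether | C/C=C(/C)C(=O)O[C@@H]1[C@@H](OC(=O)CC(C)C)[C@@H](O[Si](C)(C)C(C)(C)C)[C@@]2(C)[C@@H]3C(=O)C=C(C)[C@H]2[C@@H]3C1(C)C | intermediate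
35 | CNP0128158.1 | C/C=C(/C)C(=O)O[C@@H]1[C@@H](OC(=O)CC(C)C)[C@@H](O)[C@@]2(C)[C@@H]3C(=O)C=C(C)[C@H]2[C@@H]3C1(C)C | target

## Step count and risks

Total step count: 17. Longest linear sequence: 17 steps (from 1 and 2).

**Step 9 (key step, proposed new method).**
- Risk: The ring closure may be too slow. Ketenes add sluggishly to E-1,2-disubstituted double bonds and C5 is neopentyl, so dimerisation or hydrolysis of the ketene could take over. Insufficient face selection by C9 is the second risk.
- Fallback: It sets out from 17 and returns at 20. The bond set is kept, but the neutral heterocumulene is replaced by a cation that reacts stepwise, as in the known intramolecular keteniminium–alkene cycloaddition, which also engages unactivated 1,2-disubstituted alkenes. Acid chloride 18 and pyrrolidine give the pyrrolidine amide F1. Tf2O and 2,6-di-tert-butyl-4-methylpyridine in 1,2-dichloroethane at 80 °C convert it into the keteniminium triflate F2. This should close to the cyclobutaniminium triflate F3, and aqueous NaHCO3 hydrolyses it to 20.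

**Step 15.**
- Risk: The SN2 opening may be slow or unselective. The carboxylate must enter at C8 on the face that carries the neighbouring silyl ether, next to an electron-withdrawing C–O bond. Prolonged heating invites acyl or silyl migration.
- Fallback: It sets out from 27 and returns at 31, and it replaces the epoxide by a far better leaving group. OsO4 with N-methylmorpholine N-oxide dihydroxylates C7=C8 anti to the silyl ether to the cis-diol F4. SOCl2 and Et3N give the cyclic sulfite F5, and RuCl3 with NaIO4 gives the cyclic sulfate F6. Cesium isovalerate 30 opens F6 at C8 with inversion to the C7 hydrogen sulfate F7, and dilute H2SO4 in wet THF cleaves it to 31.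

**Step 12.**
- Risk: The Lewis acid may ionise the allylic silyl ether, or the reaction may stop at chloride capture of the C3 cation instead of completing the hydrogen transfer. In addition, only the C11 epimer with the formyl group next to the isopropenyl group can react.
- Fallback: It sets out from 24 and returns at 27, and it closes C2=C3 by metathesis instead of C1–C2 by an ene reaction. Vinylmagnesium bromide gives the allylic alcohol F8, and Dess–Martin periodinane gives the vinyl ketone F9, which can be epimerised at C11. Ring-closing metathesis with the second-generation Grubbs catalyst joins the vinyl ketone to the isopropenyl group. The hindered C7=C8 bond should not take part.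

**Step 10.**
- Risk: Addition of the bulky ylide to a carbonyl flanked by the quaternary C10 and by C5 may be too slow, with decay of the ylide.
- Fallback: It sets out from 20 and returns at 24. Reductive cyanation with tosylmethyl isocyanide and KOtBu in 1,2-dimethoxyethane/tBuOH, a small nucleophile, gives the nitrile F10, which equilibrates at C11 under the reaction conditions. iBu2AlH followed by acidic work-up gives 24.

**Step 6.**
- Risk: Enal 10 may isomerise from Z to E before the aldol addition, promoted by the amine salt or the boron Lewis acid and driven by strain between the formyl group and the CMe2 group.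
- Fallback: It sets out from 5 and returns at 14, and it carries C7–C8 as an alkyne through the aldol step. Dimethyl (1-diazo-2-oxopropyl)phosphonate with K2CO3 in MeOH gives the alkyne F11. n-BuLi followed by DMF gives the ynal F12. Boron enolate 12 adds to it to give the propargylic aldol adduct F13. Zn activated with Cu(OAc)2 and AgNO3 in MeOH/H2O reduces the activated triple bond to the Z alkene without touching the diene.

## Further compounds

F1 | step 9 | pyrrolidine amide of 17 | O=C(N1CCCC1)[C@@H](C)[C@H](O[Si](C)(C)C(C)(C)C)/C=C\C(C)(C)/C=C/C(C)=C
F2 | step 9 | keteniminium triflate | CC(=C=[N+]1CCCC1)[C@H](O[Si](C)(C)C(C)(C)C)/C=C\C(C)(C)/C=C/C(C)=C.[O-]S(=O)(=O)C(F)(F)F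
F3 | step 9 | cyclobutaniminium triflate | C1=C[C@@H](O[Si](C)(C)C(C)(C)C)[C@@]2(C)C(=[N+]3CCCC3)[C@H]([C@@H]2C(C)=C)C1(C)C.[O-]S(=O)(=O)C(F)(F)F
F4 | step 15 | 7,8-cis-diol anti to the silyl ether | O[C@@H]1[C@H](O)[C@@H](O[Si](C)(C)C(C)(C)C)[C@@]2(C)[C@@H]3C(=O)C=C(C)[C@H]2[C@@H]3C1(C)C
F5 | step 15 | 7,8-cyclic sulfite | O=S4O[C@@H]1[C@H](O4)[C@@H](O[Si](C)(C)C(C)(C)C)[C@@]2(C)[C@@H]3C(=O)C=C(C)[C@H]2[C@@H]3C1(C)C
F6 | step 15 | 7,8-cyclic sulfate | O=S4(=O)O[C@@H]1[C@H](O4)[C@@H](O[Si](C)(C)C(C)(C)C)[C@@]2(C)[C@@H]3C(=O)C=C(C)[C@H]2[C@@H]3C1(C)C
F7 | step 15 | C7 hydrogen sulfate of 31 | OS(=O)(=O)O[C@@H]1[C@@H](OC(=O)CC(C)C)[C@@H](O[Si](C)(C)C(C)(C)C)[C@@]2(C)[C@@H]3C(=O)C=C(C)[C@H]2[C@@H]3C1(C)C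
F8 | step 12 | allylic alcohol from 24 | C1=C[C@@H](O[Si](C)(C)C(C)(C)C)[C@@]2(C)[C@H](C(O)C=C)[C@H]([C@@H]2C(C)=C)C1(C)C
F9 | step 12 | vinyl ketone | C1=C[C@@H](O[Si](C)(C)C(C)(C)C)[C@@]2(C)[C@H](C(=O)C=C)[C@H]([C@@H]2C(C)=C)C1(C)C
F10 | step 10 | C11 nitrile | C1=C[C@@H](O[Si](C)(C)C(C)(C)C)[C@@]2(C)[C@H](C#N)[C@H]([C@@H]2C(C)=C)C1(C)C
F11 | step 6 | (3E)-2,5,5-trimethylhepta-1,3-dien-6-yne | C#CC(C)(C)/C=C/C(C)=C
F12 | step 6 | (5E)-4,4,7-trimethylocta-5,7-dien-2-ynal | O=CC#CC(C)(C)/C=C/C(C)=C
F13 | step 6 | propargylic aldol adduct | O=C1OC[C@H](Cc2ccccc2)N1C(=O)[C@@H](C)[C@H](O)C#CC(C)(C)/C=C/C(C)=C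
A1 | alternative 1 | 6–7 fused keto mesylate (C5–OMs, C11H2) | C1=C[C@@H](O[Si](C)(C)C(C)(C)C)[C@@]2(C)CC(=O)C=C(C)[C@H]2[C@H](OS(C)(=O)=O)C1(C)C
A2 | alternative 2 | cross-conjugated trienone with two vinyl arms | C=CC(C)(C)/C=C/C(C)=C\C(=O)/C=C(C)/[C@H](O[Si](C)(C)C(C)(C)C)C=C
A3 | alternative 2 | divinyl bicyclo[3.1.1]heptenone | C=C[C@@H](O[Si](C)(C)C(C)(C)C)[C@@]2(C)[C@@H]3C(=O)C=C(C)[C@H]2[C@@H]3C(C)(C)C=C
A4 | alternative 3 | bicyclo[3.1.1]heptan-6-one with the carbonyl on C5 | C=C1CC[C@@H]2C(=O)[C@H]1[C@@]2(C)[C@H](O[Si](C)(C)C(C)(C)C)C=C
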